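**Plan**
1. Retrosynthesis: the three phenols are masked as methyl ethers. The 20-membered ring is opened at C5–C6 of the twelve-carbon bridge, giving a diaryl ether dialdehyde with a 5-oxopentyl arm on ring A and a 7-oxoheptyl arm on ring B.
2. Enabling feature: bridge carbons C1 (on ring A, the 1,3,5-trisubstituted arene) to C12 (on ring B, the 2,6-dioxygenated arene) carry no substituent, heteroatom or stereocentre. A C5=C6 alkene of either geometry is therefore a full equivalent of the saturated bond, and rings A and B with their ether oxygen are inert to low-valent titanium.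
3. Further cuts: C10=C11 (cross-metathesis), ring A–C1 (Sonogashira coupling) and the ring A carbon–oxygen bond of the diaryl ether (Ullmann coupling), leading back to four commercial compounds.
4. Forward order: diaryl ether, ring B arm, ring A arm, saturation, double oxidation, macrocyclisation (the only ring formed; both arenes are bought), saturation, demethylation.
5. Stereochemistry: the target has no stereocentre and no double bond in the bridge. The alkene geometries at C10=C11 and C5=C6 are erased by hydrogenation.

Key step: step 6

Remark: bridge carbons are labelled C1 (bonded to ring A) to C12 (bonded to ring B). Where an alkene is expected as an E/Z mixture, the E isomer is drawn and both isomers are carried on together.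

Step 1
Reactants: 1 4-allyl-2,6-dimethoxyphenol; 2 1,3-dibromo-5-methoxybenzene
Product: 3 5-allyl-2-(3-bromo-5-methoxyphenoxy)-1,3-dimethoxybenzene
Conditions: CuI (10 mol%), picolinic acid (20 mol%), K3PO4 (2 equiv), 2 (3 equiv), DMSO, 90 °C
Reagents that add atoms: none
Why: Ligand-accelerated Ullmann diaryl ether synthesis, in which picolinic acid-bound monovalent copper is known to arylate phenoxides flanked by two ortho substituents, the threefold excess of the symmetrical dibromide 2 holds the reaction at monoarylation, and K3PO4 at 90 °C is too weak a base to pull the allyl double bond into conjugation.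

Step 2
Reactants: 3 5-allyl-2-(3-bromo-5-methoxyphenoxy)-1,3-dimethoxybenzene; 4 hex-5-en-1-ol
Product: 5 (E)-7-[4-(3-bromo-5-methoxyphenoxy)-3,5-dimethoxyphenyl]hept-5-en-1-ol (E drawn, Z isomer also expected)
Conditions: 4 (4 equiv), second-generation Grubbs catalyst (H2IMes)(PCy3)Cl2Ru=CHPh (5 mol%), 1,4-benzoquinone (10 mol%), CH2Cl2, 40 °C
Reagents that add atoms: none
Why: Olefin cross-metathesis between two unhindered terminal alkenes, in which the excess of cheap 4 pushes the statistical product distribution towards the cross product, 1,4-benzoquinone intercepts ruthenium hydrides that could migrate the allyl double bond, and placement ahead of the alkyne-introducing step rules out enyne metathesis.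

Step 3
Reactants: 5 (E)-7-[4-(3-bromo-5-methoxyphenoxy)-3,5-dimethoxyphenyl]hept-5-en-1-ol; 6 pent-4-yn-1-ol
Product: 7 (E)-7-{4-[3-(5-hydroxypent-1-yn-1-yl)-5-methoxyphenoxy]-3,5-dimethoxyphenyl}hept-5-en-1-ol
Conditions: 6 (1.5 equiv), PdCl2(PPh3)2 (5 mol%), CuI (10 mol%), Et3N/DMF, degassed, 80 °C
Reagents that add atoms: none
Why: Sonogashira coupling, in which zerovalent palladium formed in situ inserts into the aryl C–Br bond (activated inductively by the two meta oxygen substituents), the copper acetylide of 6 transmetallates and reductive elimination forms the ring A–C1 bond, while the free hydroxyl groups and the internal alkene are bystanders.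

Step 4
Reactants: 7 (E)-7-{4-[3-(5-hydroxypent-1-yn-1-yl)-5-methoxyphenoxy]-3,5-dimethoxyphenyl}hept-5-en-1-ol
Product: 8 7-{4-[3-(5-hydroxypentyl)-5-methoxyphenoxy]-3,5-dimethoxyphenyl}heptan-1-ol
Conditions: H2 (1 atm), 10% Pd/C, EtOAc/MeOH, rt
Reagents that add atoms: none
Why: Heterogeneous catalytic hydrogenation adds three equivalents of H2 to the alkyne and to either alkene isomer in one operation, and since the molecule holds no benzylic C–O bond, halogen or other reducible group only the two arms change.

Step 5
Reactants: 8 7-{4-[3-(5-hydroxypentyl)-5-methoxyphenoxy]-3,5-dimethoxyphenyl}heptan-1-ol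
Product: 9 7-{3,5-dimethoxy-4-[3-methoxy-5-(5-oxopentyl)phenoxy]phenyl}heptanal (dialdehyde)
Conditions: Dess–Martin periodinane (2.5 equiv), CH2Cl2, 0 °C to rt
Reagents that add atoms: none
Why: Dess–Martin oxidation takes both primary alcohols to the aldehyde level in a non-aqueous medium where no hydrate can form and overoxidation to the acid is therefore excluded, and the aryl ethers are inert to the reagent.

Step 6
Reactants: 9 7-{3,5-dimethoxy-4-[3-methoxy-5-(5-oxopentyl)phenoxy]phenyl}heptanal
Product: 11 (E)-1^5,3^2,3^6-trimethoxy-2-oxa-1(1,3),3(1,4)-dibenzenacyclopentadecaphan-10-ene (20-membered cycloalkene with the double bond at C5=C6; E drawn), via cyclic titanium pinacolate 10 (not isolated)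
Conditions: TiCl3(DME)1.5 (12 equiv), Zn–Cu couple (40 equiv), DME, reflux, 4 h; then 9 in DME by syringe pump over 30 h, reflux
Reagents that add atoms: none
Why: Intramolecular McMurry reductive carbonyl coupling: the finely divided low-valent titanium made from TiCl3(DME)1.5 and Zn–Cu passes one electron to each formyl group of 9, the two surface-bound ketyl radicals combine to form the C5–C6 bond as the titanium pinacolate 10, and at reflux both C–O bonds break in favour of strong Ti–O bonds to leave the C5=C6 alkene 11. The closest known reaction type is the titanium-induced cyclisation of long-chain α,ω-dialdehydes to medium and large cycloalkenes, which is established for rings of comparable and larger size. The 20-membered ring closes end to end, the terminal carbon of the five-carbon arm on ring A bonding to the terminal carbon of the seven-carbon arm on ring B, so that both former carbonyl carbons become ring members. No lasting stereocentre is made: the two carbinol centres of 10 vanish on deoxygenation, and the geometry of 11 is left uncontrolled because step 7 removes the double bond. The selectivity needed is ring closure over intermolecular coupling, secured by syringe-pump addition into a large excess of reductant (pseudo-high dilution) and by the template effect of the metal surface, on which both ketyls sit before they meet, so that the usual entropic penalty of a large ring is damped. Chemoselectivity is built into the substrate, which beside the two aldehydes holds only aryl ethers, arene rings and methylene groups, all inert to low-valent titanium.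

Step 7
Reactants: 11 (E)-1^5,3^2,3^6-trimethoxy-2-oxa-1(1,3),3(1,4)-dibenzenacyclopentadecaphan-10-ene
Product: 12 1^5,3^2,3^6-trimethoxy-2-oxa-1(1,3),3(1,4)-dibenzenacyclopentadecaphane (saturated macrocycle, trimethyl ether of the target)
Conditions: H2 (1 atm), 10% Pd/C, EtOAc, rt
Reagents that add atoms: none
Why: Catalytic hydrogenation of an isolated 1,2-disubstituted alkene, in which both geometric isomers of 11 converge on the same saturated twelve-carbon bridge and the aryl ethers are untouched.

Step 8
Reactants: 12 1^5,3^2,3^6-trimethoxy-2-oxa-1(1,3),3(1,4)-dibenzenacyclopentadecaphane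
Product: 14 2-oxa-1(1,3),3(1,4)-dibenzenacyclopentadecaphane-1^5,3^2,3^6-triol (CNP0314249.0), via tris(dibromoboryl) ether 13 (not isolated)
Conditions: BBr3 (6 equiv), CH2Cl2, −78 °C to rt; then H2O, 0 °C
Reagents that add atoms: none
Why: Lewis acid-mediated cleavage of aryl methyl ethers, in which BBr3 binds each methoxy oxygen and bromide removes the methyl group by SN2 attack to give the boron aryloxide 13 that water hydrolyses to the free phenols, whereas the diaryl ether oxygen carries no sp3 carbon and so cannot be cleaved this way.

**Compound list**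
1 | 4-allyl-2,6-dimethoxyphenol | C=CCc1cc(OC)c(O)c(OC)c1 | starting material
2 | 1,3-dibromo-5-methoxybenzene | COc1cc(Br)cc(Br)c1 | starting material
3 | 5-allyl-2-(3-bromo-5-methoxyphenoxy)-1,3-dimethoxybenzene | C=CCc1cc(OC)c(Oc2cc(Br)cc(OC)c2)c(OC)c1 | intermediate
4 | hex-5-en-1-ol | C=CCCCCO | starting material
5 | (E)-7-[4-(3-bromo-5-methoxyphenoxy)-3,5-dimethoxyphenyl]hept-5-en-1-ol (E drawn) | OCCCC/C=C/Cc1cc(OC)c(Oc2cc(Br)cc(OC)c2)c(OC)c1 | intermediate
6 | pent-4-yn-1-ol | C#CCCCO | starting material
7 | (E)-7-{4-[3-(5-hydroxypent-1-yn-1-yl)-5-methoxyphenoxy]-3,5-dimethoxyphenyl}hept-5-en-1-ol (E drawn) | OCCCC/C=C/Cc1cc(OC)c(Oc2cc(C#CCCCO)cc(OC)c2)c(OC)c1 | intermediate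
8 | 7-{4-[3-(5-hydroxypentyl)-5-methoxyphenoxy]-3,5-dimethoxyphenyl}heptan-1-ol | OCCCCCCCc1cc(OC)c(Oc2cc(CCCCCO)cc(OC)c2)c(OC)c1 | intermediate
9 | 7-{3,5-dimethoxy-4-[3-methoxy-5-(5-oxopentyl)phenoxy]phenyl}heptanal | O=CCCCCc1cc(OC)cc(Oc2c(OC)cc(CCCCCCC=O)cc2OC)c1 | intermediate
10 | cyclic titanium pinacolate, the C5,C6-diolate of the closed 20-membered ring bound to titanium (diastereomer mixture, not isolated) | COc1cc2cc(c1)Oc1c(OC)cc(cc1OC)CCCCCCC3O[Ti]OC3CCCC2 | intermediate
11 | (E)-1^5,3^2,3^6-trimethoxy-2-oxa-1(1,3),3(1,4)-dibenzenacyclopentadecaphan-10-ene (C5=C6 cycloalkene, E drawn) | COc1cc2cc(c1)Oc1c(OC)cc(cc1OC)CCCCCC/C=C/CCCC2 | intermediate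
12 | 1^5,3^2,3^6-trimethoxy-2-oxa-1(1,3),3(1,4)-dibenzenacyclopentadecaphane | COc1cc2cc(c1)Oc1c(OC)cc(cc1OC)CCCCCCCCCCCC2 | intermediate
13 | tris(dibromoboryl) ether of the target (each phenol oxygen bearing BBr2, not isolated) | BrB(Br)Oc1cc2cc(c1)Oc1c(OB(Br)Br)cc(cc1OB(Br)Br)CCCCCCCCCCCC2 | intermediate
14 | 2-oxa-1(1,3),3(1,4)-dibenzenacyclopentadecaphane-1^5,3^2,3^6-triol (CNP0314249.0) | Oc1cc2cc(c1)Oc1c(O)cc(cc1O)CCCCCCCCCCCC2 | target

**Total step count:** 8
**Longest linear sequence:** 8 steps (from 1 or 2 to 14)

**Steps most likely to fail**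

Step 6 (macrocyclisation). Three processes could lower the return of the ring:
- intermolecular ketyl coupling leading to oligomerisation
- stalling at the pinacolate stage
- plain reduction of the formyl groups

The fallback makes the same C5=C6 bond by ring-closing olefin metathesis. Setting out from 9, double Wittig methylenation (MePPh3Br, KOtBu, THF, 0 °C) should give the diene 2-[3-(hex-5-en-1-yl)-5-methoxyphenoxy]-1,3-dimethoxy-5-(oct-7-en-1-yl)benzene F1. Ring closure of this diene uses second-generation Grubbs catalyst (H2IMes)(PCy3)Cl2Ru=CHPh in dilute CH2Cl2 at reflux, with loss of ethene. It comes back to the route at 11.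

Step 2 (cross-metathesis). Two processes are the concern:
- homodimerisation of either partner
- ruthenium hydride-induced double-bond migration followed by metathesis, which would cut a CH2 unit out of the arm and give a homologue that is hard to remove

The fallback fixes the carbon count by carbonyl olefination.
- Setting out from 3, Lemieux–Johnson cleavage (OsO4 cat., NaIO4, 2,6-lutidine, dioxane/H2O, rt) should give [4-(3-bromo-5-methoxyphenoxy)-3,5-dimethoxyphenyl]acetaldehyde F2.
- In parallel, 5-bromopentan-1-ol and PPh3 (MeCN, reflux) give (5-hydroxypentyl)triphenylphosphonium bromide F3.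
- The ylide alkoxide from this salt and two equivalents of NaHMDS (THF, −78 °C to rt) should react with the aldehyde in a Wittig reaction. The product is (Z)-7-[4-(3-bromo-5-methoxyphenoxy)-3,5-dimethoxyphenyl]hept-5-en-1-ol F4, the geometric isomer of 5.
- Sonogashira coupling with 6 under the conditions of step 3 should give (Z)-7-{4-[3-(5-hydroxypent-1-yn-1-yl)-5-methoxyphenoxy]-3,5-dimethoxyphenyl}hept-5-en-1-ol F5.
- Hydrogenation under the conditions of step 4 comes back to the route at 8.

Step 1 (diaryl ether). Three processes are possible:
- slow C–O bond formation at a phenoxide crowded by two ortho methoxy groups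
- a second arylation at the remaining C–Br bond
- base-induced migration of the allyl double bond on long heating

The fallback is an oxidative Chan–Lam coupling at room temperature. Setting out from 1, it uses commercial (3-bromo-5-methoxyphenyl)boronic acid (OB(O)c1cc(Br)cc(OC)c1), Cu(OAc)2, pyridine and 4 Å molecular sieves in CH2Cl2 under air. The C–O bond forms only at the boron-bearing carbon, the single bromine stays in place, and no strong base or heat is applied. It comes back to the route at 3 and makes no compound outside the list (entry F0).

**Further compounds**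
F1 | step 6 | 2-[3-(hex-5-en-1-yl)-5-methoxyphenoxy]-1,3-dimethoxy-5-(oct-7-en-1-yl)benzene | C=CCCCCc1cc(OC)cc(Oc2c(OC)cc(CCCCCCC=C)cc2OC)c1
F2 | step 2 | [4-(3-bromo-5-methoxyphenoxy)-3,5-dimethoxyphenyl]acetaldehyde | O=CCc1cc(OC)c(Oc2cc(Br)cc(OC)c2)c(OC)c1
F3 | step 2 | (5-hydroxypentyl)triphenylphosphonium bromide | OCCCCC[P+](c1ccccc1)(c1ccccc1)c1ccccc1.[Br-]
F4 | step 2 | (Z)-7-[4-(3-bromo-5-methoxyphenoxy)-3,5-dimethoxyphenyl]hept-5-en-1-ol | OCCCC/C=C\Cc1cc(OC)c(Oc2cc(Br)cc(OC)c2)c(OC)c1
F5 | step 2 | (Z)-7-{4-[3-(5-hydroxypent-1-yn-1-yl)-5-methoxyphenoxy]-3,5-dimethoxyphenyl}hept-5-en-1-ol | OCCCC/C=C\Cc1cc(OC)c(Oc2cc(C#CCCCO)cc(OC)c2)c(OC)c1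
F0 | step 1 | none | none
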